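**Retrosynthetic overview**
Numbering (lignan style): ring 1 = O–C7(H)(guaiacyl)–C8–C8'–C9'H2; ring 2 = O–C7'(H)(dihydrobenzofuranyl)–C8'–C8–C9H2; the target is the bis-endo furofuran (H7, H8, H8', H7' all cis) joined to a 2,3-cis-dihydrobenzofuran.
Endgame: debenzylation; ring 1 is closed last by forming C7–C8 from an aryl oxocarbenium ion tethered on O–C9' onto the enol ether C8=C9 of a ring-2 2,3-dihydrofuran, then hydride at C9 (ring C9–O kept).
That dihydrofuran is the ring-2 γ-lactone two redox steps down (lactol, dehydration); the lactone is made in the key step.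
Enabling feature: in ring 2 the oxygen sits on benzylic C7', its other neighbour C9 is a CH2 joined through C8 to C8', and the aryl group on C7' is cis to C9' on C8'; with C9 raised to the acyl level, ring 2 is a cis-4,5-disubstituted γ-butyrolactone = aldehyde (C7'=O of the dihydrobenzofuran fragment) + enal homoenolate (C9 = C1, C8 = C2, C8' = C3, C9' = C4), giving the C7'–C8' bond, the C9–O ring closure and two stereocentres in one fragment union.
First ring: the cis-dihydrobenzofuran by enantioselective dirhodium-carbenoid C–H insertion of an aryldiazoacetate made from methyl 5-iodovanillate; ring order: dihydrobenzofuran, ring 2, ring 1.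
Key step: step 9

Assumption: Rh2(R-PTTL)4 in step 3 is taken to induce the configurations drawn; if it induces the opposite sense, its mirror-image form is used and nothing else changes. Step 9 is written for the triazolium enantiomer that gives the lactone drawn.
Abbreviation: DBF = (2S,3S)-2-[4-(benzyloxy)-3-methoxyphenyl]-3-[(benzyloxy)methyl]-7-methoxy-2,3-dihydro-1-benzofuran-5-yl (2,3-cis).

**Step 1**
Reactants: 1 methyl 4-hydroxy-3-iodo-5-methoxybenzoate; 2 [4-(benzyloxy)-3-methoxyphenyl]methanol
Product: 3 methyl 4-{[4-(benzyloxy)-3-methoxyphenyl]methoxy}-3-iodo-5-methoxybenzoate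
Conditions: PPh3, DIAD, THF, 0 °C → rt
Reagents that add atoms: none
Why: Mitsunobu etherification, in which the acidic phenol (para ester, ortho iodine) is alkylated by the activated primary benzylic alcohol while the ester and the aryl iodide stay untouched; no stereocentre is formed.

**Step 2**
Reactants: 3 aryl iodide; 4 ethyl diazoacetate
Product: 5 methyl 4-{[4-(benzyloxy)-3-methoxyphenyl]methoxy}-3-(1-diazo-2-ethoxy-2-oxoethyl)-5-methoxybenzoate
Conditions: Pd(PPh3)4 (5 mol %), Ag2CO3 (0.5 equiv), Et3N, toluene, rt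
Reagents that add atoms: none
Why: Palladium-catalysed cross-coupling of an aryl iodide with the C–H bond of a diazoacetate (oxidative addition to zerovalent palladium, base-assisted palladation of the diazo carbon, reductive elimination with the diazo group intact), with Ag2CO3 taking up iodide; no stereocentre is formed.

**Step 3**
Reactants: 5 aryldiazoacetate
Product: 6 3-ethyl 5-methyl (2S,3R)-2-[4-(benzyloxy)-3-methoxyphenyl]-7-methoxy-2,3-dihydro-1-benzofuran-3,5-dicarboxylate (2,3-cis)
Conditions: Rh2(R-PTTL)4 (dirhodium tetrakis[N-phthaloyl-(R)-tert-leucinate], 1 mol %), toluene, −60 °C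
Reagents that add atoms: none
Why: Intramolecular 1,5 C–H insertion of the dirhodium carbenoid into the O–CH2–aryl bond, activated by the ether oxygen and the electron-rich aryl group, closes the dihydrofuran ring; C2 and C3 are set together in the concerted insertion, the chiral carboxylate ligands selecting one enantiotopic hydrogen and delivering the kinetic 2,3-cis ester as known for 2-(benzyloxy)phenyl diazoacetates.

**Step 4**
Reactants: 6 cis diester
Product: 7 [(2S,3S)-2-[4-(benzyloxy)-3-methoxyphenyl]-7-methoxy-2,3-dihydro-1-benzofuran-3,5-diyl]dimethanol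
Conditions: LiAlH4, THF, −20 → 0 °C
Reagents that add atoms: none
Why: Hydride reduction of both esters with LiAlH4 at low temperature, which is faster than enolisation at C3, so the cis relation set in step 3 is carried into the diol.

**Step 5**
Reactants: 7 diol
Product: 8 (2S,3S)-2-[4-(benzyloxy)-3-methoxyphenyl]-3-(hydroxymethyl)-7-methoxy-2,3-dihydro-1-benzofuran-5-carbaldehyde
Conditions: MnO2, CH2Cl2, rt
Reagents that add atoms: none
Why: Chemoselective MnO2 oxidation of the benzylic alcohol to the aldehyde, the aliphatic primary alcohol and both stereocentres being inert to this reagent.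

**Step 6**
Reactants: 8 hydroxy aldehyde
Product: 9 DBF–CHO, (2S,3S)-2-[4-(benzyloxy)-3-methoxyphenyl]-3-[(benzyloxy)methyl]-7-methoxy-2,3-dihydro-1-benzofuran-5-carbaldehyde
Conditions: BnBr, Ag2O, CH2Cl2 (anhydrous), rt, dark
Reagents that add atoms: benzyl bromide, BrCc1ccccc1
Why: Silver-oxide-promoted Williamson benzylation of the primary alcohol under neutral, anhydrous conditions that spare the aryl aldehyde and the cis stereocentres.

**Step 7**
Reactants: 10 (E)-but-2-ene-1,4-diol
Product: 11 (E)-4-[(triethylsilyl)oxy]but-2-en-1-ol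
Conditions: NaH (1.0 equiv), THF, 0 °C; then Et3SiCl
Reagents that add atoms: chlorotriethylsilane, CC[Si](Cl)(CC)CC
Why: Monosilylation of a symmetrical diol through its monosodium alkoxide, which reacts once with the silyl chloride; the E double bond is untouched.

**Step 8**
Reactants: 11 allylic alcohol
Product: 12 (E)-4-[(triethylsilyl)oxy]but-2-enal
Conditions: MnO2, CH2Cl2, rt
Reagents that add atoms: none
Why: Allylic oxidation with MnO2 gives the conjugated aldehyde with retention of the E geometry and of the silyl ether.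

**Step 9**
Reactants: 9 DBF–CHO; 12 (E)-4-[(triethylsilyl)oxy]but-2-enal
Product: 13 (4S,5S)-5-DBF-4-{[(triethylsilyl)oxy]methyl}oxolan-2-one (4,5-cis)
Conditions: cis-2-mesityl-5a,10b-dihydro-4H,6H-indeno[2,1-b][1,2,4]triazolo[4,3-d][1,4]oxazin-2-ium chloride (10 mol %; the antipode that gives (4S,5S)-13), DBU (15 mol %), Ti(OiPr)4 (20 mol %), 4 Å MS, CH2Cl2, rt; 12 added over 6 h
Reagents that add atoms: none
Why: The carbene generated from the triazolium salt adds to the formyl group of 12, and the resulting conjugated Breslow-type adduct reacts as a homoenolate through its β-carbon (C8') with the carbonyl carbon of the titanium-bound aldehyde 9 (C7'); tautomerisation then gives an acyl azolium at C9, which the new C7' alkoxide attacks, so that the C9–O bond closes ring 2 and the carbene is released. The closest known reaction type is the carbene-catalysed homoenolate annulation of enals with aromatic aldehydes to cis-4,5-disubstituted γ-butyrolactones, including its enantioselective variants with chiral triazolium salts and a Lewis-acid co-catalyst. Ring 2 closes by 5-exo-trig acyl substitution (lactonisation of the alkoxide on the acyl azolium). C7' and C8' are both created in the C–C bond-forming event: their cis relation (aryl group cis to the CH2OSiEt3 arm, the later endo aryl group) follows from the compact transition state in which the aldehyde oxygen and the enol oxygen of the Breslow adduct are held together by titanium or a hydrogen bond, and their absolute sense from the aminoindanol backbone of the carbene, which blocks one face of the extended enol; the remote stereocentres of 9 take no part. The step needs β-carbon (homoenolate) instead of acyl-anion reactivity and cross- instead of self-annulation of the enal: the N-mesityl triazolium is known to favour the homoenolate path, 9 cannot enolise, 12 is added slowly so that its concentration stays low, and Ti(OiPr)4 offsets the low electrophilicity of the electron-rich aldehyde.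

**Step 10**
Reactants: 13 lactone
Product: 14 (4S,5S)-5-DBF-4-{[(triethylsilyl)oxy]methyl}oxolan-2-ol (anomers)
Conditions: iBu2AlH, CH2Cl2, −78 °C; aq. potassium sodium tartrate work-up
Reagents that add atoms: none
Why: Half-reduction of the γ-lactone with iBu2AlH at −78 °C, where the tetrahedral aluminium alkoxide survives until work-up, gives the lactol (anomers) without touching C7', C8' or the ring C9–O bond.

**Step 11**
Reactants: 14 lactol
Product: 15 triethyl{[(2S,3S)-2-DBF-2,3-dihydrofuran-3-yl]methoxy}silane (2,3-cis)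
Conditions: MsCl, Et3N, CH2Cl2, −20 °C → reflux
Reagents that add atoms: none
Why: Lactol dehydration by mesylation of the anomeric hydroxyl and amine-induced elimination, as used for furanoid glycals, gives the cyclic enol ether under basic conditions that protect it and leave the 2,3-cis centres unchanged.

**Step 12**
Reactants: 16 4-(benzyloxy)-3-methoxybenzaldehyde
Product: 17 1-(benzyloxy)-4-(dimethoxymethyl)-2-methoxybenzene
Conditions: HC(OMe)3, TsOH·H2O (cat.), MeOH, rt
Reagents that add atoms: trimethyl orthoformate, COC(OC)OC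
Why: Acid-catalysed acetalisation of the aromatic aldehyde driven by trimethyl orthoformate as water scavenger; no stereocentre is formed.

**Step 13**
Reactants: 15 dihydrofuran silyl ether; 17 dimethyl acetal
Product: 19 (1S,3aS,4S,6aS)-1-[4-(benzyloxy)-3-methoxyphenyl]-4-DBF-tetrahydro-1H,3H-furo[3,4-c]furan (both aryl groups endo), via methyl acetal 18 (not isolated)
Conditions: TMSOTf (0.3 equiv), 4 Å MS, CH2Cl2, −78 °C; then Et3SiH, −78 → −40 °C; Et3N quench
Reagents that add atoms: none
Why: TMSOTf-promoted transacetalisation of the silyl ether with 17 gives an aryl oxocarbenium ion tethered on O–C9' that is attacked by the enol ether carbon C8 on the face carrying the tether (oxocarbenium–enol ether cyclisation of the Prins/Mukaiyama type, which closes ring 1), so that C8 is fixed by the cis ring fusion and C7 by the kinetically preferred compact transition state that places the aryl group endo at low temperature, and the ring-2 oxocarbenium ion, trapped as methyl acetal 18, is then reduced at C9 by ionic hydrogenation with Et3SiH with the ring C9–O bond intact.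

**Step 14**
Reactants: 19 tribenzyl ether
Product: 20 4-[(2S,3S)-3-(hydroxymethyl)-5-[(1S,3aS,4S,6aS)-4-(4-hydroxy-3-methoxyphenyl)tetrahydro-1H,3H-furo[3,4-c]furan-1-yl]-7-methoxy-2,3-dihydro-1-benzofuran-2-yl]-2-methoxyphenol (target)
Conditions: H2 (1 atm), Pd/C (10 %), EtOAc–MeOH, rt
Reagents that add atoms: none
Why: Hydrogenolysis of the two aryl benzyl ethers and the alkyl benzyl ether over palladium on carbon, the cyclic benzylic C–O bonds of the furofuran and dihydrobenzofuran being cleaved much more slowly, so that the reaction is stopped after uptake of three equivalents of hydrogen; no stereocentre is affected.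

**Compound list**
1 | methyl 4-hydroxy-3-iodo-5-methoxybenzoate (methyl 5-iodovanillate) | COC(=O)c1cc(I)c(O)c(OC)c1 | starting material
2 | [4-(benzyloxy)-3-methoxyphenyl]methanol | OCc1ccc(OCc2ccccc2)c(OC)c1 | starting material
3 | methyl 4-{[4-(benzyloxy)-3-methoxyphenyl]methoxy}-3-iodo-5-methoxybenzoate | COC(=O)c1cc(I)c(OCc2ccc(OCc3ccccc3)c(OC)c2)c(OC)c1 | intermediate
4 | ethyl diazoacetate | CCOC(=O)C=[N+]=[N-] | starting material
5 | methyl 4-{[4-(benzyloxy)-3-methoxyphenyl]methoxy}-3-(1-diazo-2-ethoxy-2-oxoethyl)-5-methoxybenzoate | CCOC(=O)C(=[N+]=[N-])c1cc(C(=O)OC)cc(OC)c1OCc1ccc(OCc2ccccc2)c(OC)c1 | intermediate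
6 | 3-ethyl 5-methyl (2S,3R)-2-[4-(benzyloxy)-3-methoxyphenyl]-7-methoxy-2,3-dihydro-1-benzofuran-3,5-dicarboxylate (2,3-cis) | COC(=O)c1cc(OC)c2c(c1)[C@@H](C(=O)OCC)[C@@H](c1ccc(OCc3ccccc3)c(OC)c1)O2 | intermediate
7 | [(2S,3S)-2-[4-(benzyloxy)-3-methoxyphenyl]-7-methoxy-2,3-dihydro-1-benzofuran-3,5-diyl]dimethanol (2,3-cis) | OCc1cc(OC)c2c(c1)[C@@H](CO)[C@@H](c1ccc(OCc3ccccc3)c(OC)c1)O2 | intermediate
8 | (2S,3S)-2-[4-(benzyloxy)-3-methoxyphenyl]-3-(hydroxymethyl)-7-methoxy-2,3-dihydro-1-benzofuran-5-carbaldehyde | O=Cc1cc(OC)c2c(c1)[C@@H](CO)[C@@H](c1ccc(OCc3ccccc3)c(OC)c1)O2 | intermediate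
9 | (2S,3S)-2-[4-(benzyloxy)-3-methoxyphenyl]-3-[(benzyloxy)methyl]-7-methoxy-2,3-dihydro-1-benzofuran-5-carbaldehyde (DBF–CHO) | O=Cc1cc(OC)c2c(c1)[C@@H](COCc1ccccc1)[C@@H](c1ccc(OCc3ccccc3)c(OC)c1)O2 | intermediate
10 | (E)-but-2-ene-1,4-diol | OC/C=C/CO | starting material
11 | (E)-4-[(triethylsilyl)oxy]but-2-en-1-ol | CC[Si](CC)(CC)OC/C=C/CO | intermediate
12 | (E)-4-[(triethylsilyl)oxy]but-2-enal | CC[Si](CC)(CC)OC/C=C/C=O | intermediate
13 | (4S,5S)-5-DBF-4-{[(triethylsilyl)oxy]methyl}oxolan-2-one (4,5-cis) | CC[Si](CC)(CC)OC[C@@H]1CC(=O)O[C@@H]1c1cc(OC)c2c(c1)[C@@H](COCc1ccccc1)[C@@H](c1ccc(OCc3ccccc3)c(OC)c1)O2 | intermediate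
14 | (4S,5S)-5-DBF-4-{[(triethylsilyl)oxy]methyl}oxolan-2-ol (mixture of anomers at C2) | CC[Si](CC)(CC)OC[C@@H]1CC(O)O[C@@H]1c1cc(OC)c2c(c1)[C@@H](COCc1ccccc1)[C@@H](c1ccc(OCc3ccccc3)c(OC)c1)O2 | intermediate
15 | triethyl{[(2S,3S)-2-DBF-2,3-dihydrofuran-3-yl]methoxy}silane (2,3-cis) | CC[Si](CC)(CC)OC[C@@H]1C=CO[C@@H]1c1cc(OC)c2c(c1)[C@@H](COCc1ccccc1)[C@@H](c1ccc(OCc3ccccc3)c(OC)c1)O2 | intermediate
16 | 4-(benzyloxy)-3-methoxybenzaldehyde | O=Cc1ccc(OCc2ccccc2)c(OC)c1 | starting material
17 | 1-(benzyloxy)-4-(dimethoxymethyl)-2-methoxybenzene | COC(OC)c1ccc(OCc2ccccc2)c(OC)c1 | intermediate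
18 | (1S,3aS,4S,6aR)-1-[4-(benzyloxy)-3-methoxyphenyl]-4-DBF-6-methoxytetrahydro-1H,3H-furo[3,4-c]furan (methyl acetal at C9, both aryl groups endo, anomers at C6) | COc1cc([C@H]2OC[C@@H]3[C@H]2C(OC)O[C@@H]3c2cc(OC)c3c(c2)[C@@H](COCc2ccccc2)[C@@H](c2ccc(OCc4ccccc4)c(OC)c2)O3)ccc1OCc1ccccc1 | intermediate (not isolated)
19 | (1S,3aS,4S,6aS)-1-[4-(benzyloxy)-3-methoxyphenyl]-4-DBF-tetrahydro-1H,3H-furo[3,4-c]furan (both aryl groups endo) | COc1cc([C@H]2OC[C@@H]3[C@H]2CO[C@@H]3c2cc(OC)c3c(c2)[C@@H](COCc2ccccc2)[C@@H](c2ccc(OCc4ccccc4)c(OC)c2)O3)ccc1OCc1ccccc1 | intermediate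
20 | 4-[(2S,3S)-3-(hydroxymethyl)-5-[(1S,3aS,4S,6aS)-4-(4-hydroxy-3-methoxyphenyl)tetrahydro-1H,3H-furo[3,4-c]furan-1-yl]-7-methoxy-2,3-dihydro-1-benzofuran-2-yl]-2-methoxyphenol | COc1cc([C@H]2OC[C@@H]3[C@H]2CO[C@@H]3c2cc(OC)c3c(c2)[C@@H](CO)[C@@H](c2ccc(O)c(OC)c2)O3)ccc1O | target

**Step count and risks**
Total step count: 14. Longest linear sequence: 11 steps (steps 1–6, 9–11, 13, 14).

Most likely to fail, step 9: self-annulation of the enal and acyl-anion (benzoin-type) pathways may outrun the cross-annulation, addition to the electron-rich aldehyde may be slow, and cis or enantiofacial discrimination may be insufficient. The fallback sets out from 9 and comes back at 13. Allylboration of 9 catalysed by (S)-3,3'-bis(2,4,6-triisopropylphenyl)-1,1'-binaphthyl-2,2'-diyl hydrogen phosphate (or its enantiomer, whichever gives the 1S,2S series) uses (Z)-1,4-bis(4,4,5,5-tetramethyl-1,3,2-dioxaborolan-2-yl)but-2-ene F1, made in one step from buta-1,3-diene and B2pin2 with Pt(PPh3)4. The (Z)-γ-substituted allylboronate should react through the chair transition state to the syn adduct, and oxidative work-up (NaBO3·4H2O) should give (1S,2S)-1-DBF-2-ethenylpropane-1,3-diol F2. Silylation of the primary hydroxyl (Et3SiCl, imidazole, −40 °C) should give (1S,2S)-1-DBF-2-{[(triethylsilyl)oxy]methyl}but-3-en-1-ol F3. Hydroboration with 9-borabicyclo[3.3.1]nonane and NaBO3 oxidation should give (1S,2S)-1-DBF-2-{[(triethylsilyl)oxy]methyl}butane-1,4-diol F4. Oxidative lactonisation (2,2,6,6-tetramethylpiperidin-1-oxyl, PhI(OAc)2, NaHCO3) closes the same C9–O bond through the lactol and returns to 13.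

Step 13: the enol ether may attack the activated acetal intermolecularly before the tether is in place, acid may equilibrate the endo aryl groups towards the exo isomers, and the cis-dihydrobenzofuran may ionise. The fallback sets out from 13 and comes back at 19, setting C7 by hydride delivery instead of by C–C bond formation. Crossed Claisen acylation of the lithium enolate of 13 (LiN(SiMe3)2, THF, −78 °C) with commercial methyl 4-(benzyloxy)-3-methoxybenzoate should give (4S,5S)-3-[4-(benzyloxy)-3-methoxybenzoyl]-5-DBF-4-{[(triethylsilyl)oxy]methyl}oxolan-2-one F5. Reductive cycloetherification of this silyloxy ketone (BiBr3, Et3SiH, MeCN, 0 °C) should close ring 1: only the C3 epimer with the aroyl group cis to the CH2OSiEt3 arm can cyclise, and the cis-fused aryl oxocarbenium ion takes hydride on its convex face, which again places the guaiacyl group endo, giving (3S,3aS,6S,6aR)-6-[4-(benzyloxy)-3-methoxyphenyl]-3-DBF-tetrahydro-1H,3H-furo[3,4-c]furan-1-one F6. Reduction with iBu2AlH at −78 °C should give the lactol (3S,3aS,6S,6aR)-6-[4-(benzyloxy)-3-methoxyphenyl]-3-DBF-tetrahydro-1H,3H-furo[3,4-c]furan-1-ol F7, and ionic hydrogenation (Et3SiH, BF3·OEt2, −78 °C) returns to 19.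

Step 2: the diazo ester may decompose on palladium (carbene dimerisation), and oxidative addition and palladation may be slow at the ortho-alkoxy, electron-rich aryl iodide. The fallback sets out from 3 and comes back at 5. Iodine–magnesium exchange (iPrMgCl·LiCl, THF, −40 °C, tolerated by the methyl ester) and acylation with diethyl oxalate should give methyl 3-(2-ethoxy-2-oxoacetyl)-4-{[4-(benzyloxy)-3-methoxyphenyl]methoxy}-5-methoxybenzoate F8. Condensation with 4-methylbenzenesulfonohydrazide should give the tosylhydrazone methyl 3-{2-ethoxy-1-[2-(4-methylbenzenesulfonyl)hydrazinylidene]-2-oxoethyl}-4-{[4-(benzyloxy)-3-methoxyphenyl]methoxy}-5-methoxybenzoate F9, and DBU-induced loss of sulfinate (Bamford–Stevens type) returns to 5.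

**Further compounds**
F1 | step 9 | (Z)-1,4-bis(4,4,5,5-tetramethyl-1,3,2-dioxaborolan-2-yl)but-2-ene | CC1(C)OB(C/C=C\CB2OC(C)(C)C(C)(C)O2)OC1(C)C
F2 | step 9 | (1S,2S)-1-DBF-2-ethenylpropane-1,3-diol | OC[C@H](C=C)[C@H](O)c1cc(OC)c2c(c1)[C@@H](COCc1ccccc1)[C@@H](c1ccc(OCc3ccccc3)c(OC)c1)O2
F3 | step 9 | (1S,2S)-1-DBF-2-{[(triethylsilyl)oxy]methyl}but-3-en-1-ol | CC[Si](CC)(CC)OC[C@H](C=C)[C@H](O)c1cc(OC)c2c(c1)[C@@H](COCc1ccccc1)[C@@H](c1ccc(OCc3ccccc3)c(OC)c1)O2
F4 | step 9 | (1S,2S)-1-DBF-2-{[(triethylsilyl)oxy]methyl}butane-1,4-diol | CC[Si](CC)(CC)OC[C@H](CCO)[C@H](O)c1cc(OC)c2c(c1)[C@@H](COCc1ccccc1)[C@@H](c1ccc(OCc3ccccc3)c(OC)c1)O2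
F5 | step 13 | (4S,5S)-3-[4-(benzyloxy)-3-methoxybenzoyl]-5-DBF-4-{[(triethylsilyl)oxy]methyl}oxolan-2-one (C3 configurationally labile, keto–enol) | CC[Si](CC)(CC)OC[C@@H]1C(C(=O)c2ccc(OCc3ccccc3)c(OC)c2)C(=O)O[C@@H]1c1cc(OC)c2c(c1)[C@@H](COCc1ccccc1)[C@@H](c1ccc(OCc3ccccc3)c(OC)c1)O2
F6 | step 13 | (3S,3aS,6S,6aR)-6-[4-(benzyloxy)-3-methoxyphenyl]-3-DBF-tetrahydro-1H,3H-furo[3,4-c]furan-1-one (both aryl groups endo) | COc1cc([C@H]2OC[C@@H]3[C@H]2C(=O)O[C@@H]3c2cc(OC)c3c(c2)[C@@H](COCc2ccccc2)[C@@H](c2ccc(OCc4ccccc4)c(OC)c2)O3)ccc1OCc1ccccc1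
F7 | step 13 | (3S,3aS,6S,6aR)-6-[4-(benzyloxy)-3-methoxyphenyl]-3-DBF-tetrahydro-1H,3H-furo[3,4-c]furan-1-ol (anomers at C1) | COc1cc([C@H]2OC[C@@H]3[C@H]2C(O)O[C@@H]3c2cc(OC)c3c(c2)[C@@H](COCc2ccccc2)[C@@H](c2ccc(OCc4ccccc4)c(OC)c2)O3)ccc1OCc1ccccc1
F8 | step 2 | methyl 3-(2-ethoxy-2-oxoacetyl)-4-{[4-(benzyloxy)-3-methoxyphenyl]methoxy}-5-methoxybenzoate | CCOC(=O)C(=O)c1cc(C(=O)OC)cc(OC)c1OCc1ccc(OCc2ccccc2)c(OC)c1
F9 | step 2 | methyl 3-{2-ethoxy-1-[2-(4-methylbenzenesulfonyl)hydrazinylidene]-2-oxoethyl}-4-{[4-(benzyloxy)-3-methoxyphenyl]methoxy}-5-methoxybenzoate | CCOC(=O)C(=NNS(=O)(=O)c1ccc(C)cc1)c1cc(C(=O)OC)cc(OC)c1OCc1ccc(OCc2ccccc2)c(OC)c1
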